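(The readings were generated by integration for an exercise, noise included.)

Monday's flask held more Z than Saturday's, yet both opened at nearly one rate per unit of L.

| setting | Saturday's | Wednesday's | Monday's | flask |
|---|---|---|---|---|
| Z | 0.49 M | 0.49 M | 0.73 M | 0.49 M |
| L | 0.61 M | 0.92 M | 1.23 M | 1.23 M |
| E | 0.31 mM | 0.31 mM | 0.31 mM | 0.31 mM |
| remark | run made earlier | run made earlier | run made earlier |  |



| run | time / h | J / % | Z / % |
|---|---|---|---|
| Saturday's | 0.667 | 3.7 | 96.0 |
| Saturday's | 1.33 | 7.5 | 92.7 |
| Saturday's | 2.00 | 10.6 | 89.2 |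
| Saturday's | 2.50 | 13.9 | 86.5 |
| Saturday's | 3.00 | 16.1 | 84.8 |
| Saturday's | 4.00 | 20.0 | 80.2 |
| Wednesday's | 0.250 | 2.1 | 98.1 |
| Wednesday's | 0.833 | 7.1 | 93.7 |
| Wednesday's | 1.33 | 10.1 | 89.7 |
| Wednesday's | 2.00 | 15.2 | 85.0 |
| Wednesday's | 3.00 | 21.3 | 78.8 |
| Wednesday's | 4.00 | 27.3 | 73.0 |
| Monday's | 0.833 | 6.1 | 94.6 |
| Monday's | 1.50 | 9.1 | 90.3 |
| Monday's | 2.50 | 15.3 | 85.2 |
| Monday's | 3.00 | 17.4 | 82.1 |
| Monday's | 4.00 | 22.3 | 77.6 |

(readings scatter by 0.3 percentage points)

- steps under discussion: L + E -> G; G <-> D; Z + D -> Q; Q <-> E + J; E <-> X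
- no earlier run changes the charge of E; that part of a forecast is a guess

Over the first reading of each run:

w = rate of making J / c_L
Saturday 0.0446 h⁻¹; Wednesday 0.0447 h⁻¹; Monday 0.0435 h⁻¹

The quantity carried is w, the rate of making J per unit of c_L at that moment. In the first instants, then, L + E reads as the rate-limiting step.

In the middle, between the last two readings of each run, with c_L taken at the midpoint:

Saturday 0.0366 h⁻¹; Wednesday 0.0367 h⁻¹; Monday 0.0330 h⁻¹

Each late value is a difference of two readings, each with a scatter of 0.3 percentage points, so it is rough. In each run w has sunk from its opening value. With this roughness, the readings do not part a w that follows the clock from one that follows the J made.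

At the end, the readings stop short of the moment asked about.

- apparent order in E when 50% of the Z are converted (percent change of the rate of making J for one percent more E charged)
- factor on the rate of making J when 50% of the Z are converted if L is charged twice over

A fixed w gives the doubled L a factor of 2.25, the ratio of c_L at that conversion. Where w sinks with the clock, more E reaches that conversion sooner and at a higher w, which puts the order in E above one. The runs leave that open, so the reckoning here, which differs from the forecast, sets the order at one or above.

The forecast gives 1 (0.85 to 1.1) for the order and 1.65 (1.3 to 2.15) for the factor, on the ground that “Every listed step is linear in catalyst”.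

The flask gives an order of 1.2 and a factor of 1.92.

    L + E → G (k = 3.43 M⁻¹ min⁻¹)
    G ⇌ D (K = 2.70, k = 10.5 min⁻¹)
    Z + D → Q (k = 149 M⁻¹ min⁻¹)
    Q ⇌ E + J (K = 0.568 M, k = 58.4 min⁻¹)
    E ⇌ X (K = 4.14, k = 0.00105 min⁻¹)

At 50% conversion, after 6.87 h, the flask reads w = 0.0261 h⁻¹, which is 0.584 of Wednesday's opening value. Part of that loss is E passing to X, which holds 16.2% of the catalyst at 5.00 h: without that path the rate is 1.26 times the actual one. The same path lifts the order in E from 1.0 to 1.2. With L charged twice over, w reads 0.0223 h⁻¹, and that path lifts the order in L from 0.92 to 1.2.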